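**Plan**

- Numbering is that of ent-kaurane: ring A is C1–C5 and C10, C6 sits on C5, C7 on C8, C20 on C10; ring C is C8, C9, C11–C14; ring D is C8, C15, C16, C13, C14; C17 sits on C16.
- Retrosynthesis: the C6 dimethyl acetal is hydrolysed last; before that the lactone C20–O bond is cut, back to a 6,7-seco acid whose C10 still carries C20 as a methyl group. This methyl group lies four bonds from the C7 carboxyl, so a hydroxyl placed on C20 closes the ring C7–O–C20–C10–C9–C8 by itself. Further cuts: C13–C16 and C15–C16 (ring D), C8–C14 and C9–C11 (ring C), C9–C10, C5–C6.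
- Forward: ring A comes from 2,4,4-trimethylcyclohex-2-enone. The C9–C10 bond is made by radical addition of a C1/C10 epoxide to an acrylate, which also closes a temporary C1–O–C7 lactone. Ring C is added by a Diels–Alder reaction with butadiene on that lactone. The lactone is opened, ring D is closed by a 5-exo radical cyclisation, oxidation states are adjusted, and the enzymatic C20 hydroxylation closes the lactone ring last.
- Stereochemistry: C1 is set by a catalytic enantioselective ketone reduction and relayed to C5 by a suprafacial [2,3] shift, then to C10 by hydroxyl-directed epoxidation and anti radical addition. C9 and C8 come from the Diels–Alder addition anti to the C20 methyl group, C13 from the bridge, C15 from exo-face hydride delivery.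

Key step: step 22

Remark: in compounds 9–17 the lactone carbonyl is C7 and the exocyclic acyl carbon on C8 is C15. Assumption: a P450 BM3 variant selective for C20 of acid 29 is taken to be obtainable by screening and directed evolution.

**Route**

Step 1
Reactants: 1 2,4,4-trimethylcyclohex-2-en-1-one
Product: 2 (1S)-2,4,4-trimethylcyclohex-2-en-1-ol
Conditions: (R)-2-methyl-CBS-oxazaborolidine (10 mol%), BH3·SMe2, THF, −20 °C; then MeOH
Reagents that add atoms: none
Why: Corey–Bakshi–Shibata reduction of an α-methyl cyclic enone, in which the alkenyl arm acts as the large group, so the (R)-catalyst should deliver hydride to the face that gives the (S)-carbinol at C1.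

Step 2
Reactants: 2 (1S)-2,4,4-trimethylcyclohex-2-en-1-ol
Product: 3 tributyl({[(1S)-2,4,4-trimethylcyclohex-2-en-1-yl]oxy}methyl)stannane
Conditions: KH, THF, 0 °C; Bu3SnCH2I, 0 °C to rt
Reagents that add atoms: tributyl(iodomethyl)stannane, CCCC[Sn](CCCC)(CCCC)CI
Why: Williamson etherification of the potassium alkoxide with the primary iodide leaves the C1 stereocentre untouched and installs the handle for the Wittig–Still rearrangement.

Step 3
Reactants: 3 tributyl({[(1S)-2,4,4-trimethylcyclohex-2-en-1-yl]oxy}methyl)stannane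
Product: 4 [(1R)-2,6,6-trimethylcyclohex-2-en-1-yl]methanol ((R)-α-cyclogeraniol; CH2OH = C6 on C5, alkene C1=C10)
Conditions: n-BuLi, THF, −78 °C; then H2O
Reagents that add atoms: none
Why: tin–lithium exchange gives the α-alkoxy carbanion, whose suprafacial Wittig–Still [2,3] rearrangement forms C5–C6 on the ring face that carried O1, so the C1 configuration is transferred to C5.

Step 4
Reactants: 4 (R)-α-cyclogeraniol
Product: 5 1,10-epoxide of 4 with the oxirane oxygen cis to the CH2OH group
Conditions: VO(acac)2 (cat.), t-BuOOH, CH2Cl2, 0 °C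
Reagents that add atoms: tert-butyl hydroperoxide, CC(C)(C)OO
Why: vanadium-catalysed hydroxyl-directed epoxidation of a homoallylic alcohol delivers oxygen to the alkene face syn to C6, which fixes C1 and C10 of the epoxide.

Step 5
Reactants: 5 syn-epoxy alcohol
Product: 6 tert-butyldimethylsilyl ether of 5
Conditions: TBSCl, imidazole, DMF, rt
Reagents that add atoms: tert-butyldimethylsilyl chloride, CC(C)(C)[Si](C)(C)Cl
Why: standard silylation of a primary alcohol under conditions that leave the epoxide intact.

Step 6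
Reactants: 6 silyl-protected epoxide; 7 2,2,2-trifluoroethyl acrylate
Product: 9 trans-fused δ-lactone O1–C7(=O)–C8H2–C9H2–C10 (C20 methyl, C6 and O1 on one face of ring A, C9 on the other), via trifluoroethyl hydroxy ester 8 (not isolated)
Conditions: Cp2TiCl2 (20 mol%), Zn dust, 2,4,6-collidine hydrochloride, THF, rt
Reagents that add atoms: none
Why: Nugent–RajanBabu reductive epoxide opening by Cp2TiCl gives the tertiary C10 radical, whose Giese addition to the acrylate should occur anti to both the C1 titanoxy group and the C5 side chain (setting C10), after which the C1 alkoxide displaces trifluoroethoxide to close the lactone.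

Step 7
Reactants: 9 1,7-lactone
Product: 10 8-[(ethylsulfanyl)carbonyl] derivative of 9 (thioester carbon = C15; C8 epimers)
Conditions: LiN(SiMe3)2 (2.2 equiv), THF, −78 °C; EtSC(O)Cl; then aq. NH4Cl
Reagents that add atoms: S-ethyl carbonochloridothioate, CCSC(Cl)=O
Why: Claisen-type C-acylation of the lactone lithium enolate with a chlorothioformate, the second equivalent of base taking up the more acidic product.

Step 8
Reactants: 10 thioester lactone
Product: 12 8,9-didehydro derivative of 10 (C8=C9 activated by the C7 lactone and the C15 thioester), via C8 phenylselenide 11 (not isolated)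
Conditions: NaH, THF, 0 °C; PhSeCl; then 30% H2O2, CH2Cl2, 0 °C to rt
Reagents that add atoms: none
Why: α-selenenylation of the 1,3-dicarbonyl followed by selenoxide syn-elimination, which can only take a hydrogen from C9 and so gives the endocyclic alkene.

Step 9
Reactants: 12 doubly activated unsaturated lactone; 13 buta-1,3-diene
Product: 14 Diels–Alder adduct (ring C = C8, C9, C11, C12=C13, C14, cis-fused to the lactone on the face opposite C20; thioester on the C20 face)
Conditions: 13 (excess), ZnCl2, CH2Cl2, 0 °C to rt, sealed tube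
Reagents that add atoms: none
Why: Lewis acid-promoted Diels–Alder reaction of a doubly activated dienophile, in which butadiene should add to the C8=C9 face anti to the axial C20 methyl group on the neighbouring C10 and suprafacial addition sets C9 and C8 together, with the ring carbonyl as C7 and the thioester as C15.

Step 10
Reactants: 14 Diels–Alder adduct; 15 ethynyltrimethylsilane
Product: 16 C15 ynone (C15(=O)–C16≡C17–SiMe3 on C8; lactone intact)
Conditions: PdCl2(dppf) (10 mol%), tri(2-furyl)phosphine, CuI, Et3N, DMF, 50 °C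
Reagents that add atoms: none
Why: Fukuyama-type palladium/copper coupling of a thioester with a terminal alkyne forms the ynone under neutral conditions that the more electrophilic lactone survives.

Step 11
Reactants: 16 ynone
Product: 17 C15 propargylic alcohols (both C15 epimers)
Conditions: NaBH4, CeCl3·7H2O, MeOH, −78 °C
Reagents that add atoms: none
Why: Luche 1,2-reduction removes the base-sensitive ynone before saponification; the C15 configuration is of no consequence because this centre is re-oxidised in step 14.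

Step 12
Reactants: 17 propargylic alcohols
Product: 19 allyl 7-ester with free C1 and C15 hydroxyls and a terminal alkyne, via lithium carboxylate 18 (not isolated)
Conditions: LiOH·H2O, THF/MeOH/H2O, 0 °C to rt; CO2 to pH 8, evaporate; allyl bromide, DMF, rt
Reagents that add atoms: lithium hydroxide, [Li+].[OH-]; allyl bromide, C=CCBr
Why: saponification opens the strained lactone and cleaves the alkynyl C–Si bond, and O-alkylation of the carboxylate salt then blocks re-lactonisation and frees ring C to flip for the next step.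

Step 13
Reactants: 19 allyl ester diol
Product: 21 allyl 1,15-dihydroxy-6-(silyloxy)-6,7-seco-ent-kaur-16-en-7-oate (C15 epimers), via C17 vinylstannane 20 (not isolated)
Conditions: Bu3SnH, AIBN (cat.), benzene, 80 °C, slow addition; then PPTS, CH2Cl2, rt
Reagents that add atoms: none
Why: stannyl radical addition to the terminal alkyne gives the C16 vinyl radical, which closes ring D by 5-exo-trig cyclisation onto C13 of the ring C alkene (the bridge allows only one configuration at C13), and protodestannylation then reveals the exocyclic methylene.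

Step 14
Reactants: 21 bicyclic diol
Product: 22 allyl 1,15-dioxo-6-(silyloxy)-6,7-seco-ent-kaur-16-en-7-oate
Conditions: Dess–Martin periodinane, NaHCO3, CH2Cl2, rt
Reagents that add atoms: none
Why: Dess–Martin oxidation of both secondary alcohols installs the C1 ketone and converges the two C15 epimers to one enone.

Step 15
Reactants: 22 diketone
Product: 23 (15R)-15-hydroxy-1-oxo compound (hydroxyl on the face of the C9–C11–C12 bridge)
Conditions: NaBH4, CeCl3·7H2O, MeOH, −78 °C
Reagents that add atoms: none
Why: Luche reduction should prefer the conjugated C15 ketone over the saturated C1 ketone shielded by the quaternary C10, and hydride should enter from the exo face (side of the C14 bridge), which sets C15 as in the target.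

Step 16
Reactants: 23 C15 alcohol
Product: 24 15-acetate
Conditions: Ac2O, DMAP (cat.), pyridine, rt
Reagents that add atoms: acetic anhydride, CC(=O)OC(C)=O
Why: DMAP-catalysed acylation of the only free hydroxyl.

Step 17
Reactants: 24 15-acetoxy 1-ketone
Product: 25 15-acetoxy-1-oxo-2-ene (ring A enone)
Conditions: IBX, DMSO, 70 °C
Reagents that add atoms: none
Why: IBX α,β-dehydrogenation of a ketone; C2 is the only enolisable position of the C1 ketone (C10 is quaternary) and the quaternary C4 stops further desaturation.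

Step 18
Reactants: 25 silyl ether
Product: 26 C6 primary alcohol
Conditions: HF·pyridine, THF, 0 °C to rt
Reagents that add atoms: none
Why: fluoride-mediated cleavage of the primary silyl ether under mildly acidic conditions that spare the acetate and the allyl ester.

Step 19
Reactants: 26 C6 alcohol
Product: 27 C6 aldehyde
Conditions: Dess–Martin periodinane, NaHCO3, CH2Cl2, 0 °C
Reagents that add atoms: none
Why: buffered Dess–Martin oxidation gives the hindered aldehyde without base, so C5 should not epimerise.

Step 20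
Reactants: 27 aldehyde
Product: 28 C6 dimethyl acetal, allyl ester
Conditions: HC(OMe)3, MeOH, PPTS (cat.), rt
Reagents that add atoms: trimethyl orthoformate, COC(OC)OC; methanol, CO
Why: acid-catalysed acetalisation driven by the orthoformate; the hindered, conjugated C1 ketone should not react.

Step 21
Reactants: 28 allyl ester
Product: 29 (15R)-15-acetoxy-6,6-dimethoxy-1-oxo-6,7-seco-ent-kaura-2,16-dien-7-oic acid
Conditions: Pd(PPh3)4 (5 mol%), morpholine, THF, 0 °C
Reagents that add atoms: none
Why: Tsuji–Trost deallylation, in which zerovalent palladium should ionise the primary allyl ester far faster than the secondary C15 acetate next to the quaternary C8, and morpholine traps the allyl fragment.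

Step 22
Reactants: 29 seco acid with C20 methyl group
Product: 31 7,20-lactone with C6 dimethyl acetal, via C20 hydroxy acid 30 (not isolated)
Conditions: P450 BM3 (CYP102A1) variant from screening and directed evolution, NADP+ (cat.), glucose dehydrogenase, D-glucose, air, KH2PO4/K2HPO4 buffer pH 8.0, DMSO (2% v/v), 25 °C
Reagents that add atoms: dioxygen, O=O
Why: Proposed new method: the haem iron-oxo intermediate takes a hydrogen atom from the C20 methyl group and hydroxyl rebound gives the δ-hydroxy acid 30. The closest known reaction types are the hydroxylation of carboxylate-bound fatty acids and terpenoid acids by BM3 variants and the oxidation of angular methyl groups by cytochrome P450 enzymes of diterpenoid biosynthesis. The ring C7–O–C20–C10–C9–C8 then closes by 6-exo-trig attack of the C20 hydroxyl on the C7 carboxyl, helped by the quaternary centres C8 and C10, and this takes the product out of reach of further oxidation. No stereocentre is formed. The step needs selectivity for C20 over the C18 and C19 methyl groups, the ring C and ring D methylenes, the exocyclic alkene and the acetal C–H bond; carboxylate binding, as with the native fatty-acid substrates, should hold C7 at the pocket and present the C20 methyl group four bonds away, and the pocket has to be fitted to 29 by evolution.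

Step 23
Reactants: 31 lactone acetal
Product: 32 target, (5R,8S,9S,10S,13R,15R)-15-acetoxy-1,6-dioxo-6,7-seco-ent-kaura-2,16-dien-7,20-olide
Conditions: PPTS (cat.), acetone/H2O, 40 °C
Reagents that add atoms: water, O
Why: mild acid-catalysed acetal hydrolysis, which the lactone, the allylic acetate and the enone should survive.

**Compound list**

1 | 2,4,4-trimethylcyclohex-2-en-1-one | CC1=CC(C)(C)CCC1=O | starting material
2 | (1S)-2,4,4-trimethylcyclohex-2-en-1-ol | O[C@H]1CCC(C)(C)C=C1C | intermediate
3 | tributyl({[(1S)-2,4,4-trimethylcyclohex-2-en-1-yl]oxy}methyl)stannane | CCCC[Sn](CCCC)(CCCC)CO[C@H]1CCC(C)(C)C=C1C | intermediate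
4 | [(1R)-2,6,6-trimethylcyclohex-2-en-1-yl]methanol | OC[C@H]1C(C)=CCCC1(C)C | intermediate
5 | (1,3,3-trimethyl-7-oxabicyclo[4.1.0]heptan-2-yl)methanol, oxirane oxygen cis to CH2OH | OC[C@@H]1C(C)(C)CC[C@@H]2O[C@]12C | intermediate
6 | tert-butyldimethylsilyl ether of 5 | CC(C)(C)[Si](C)(C)OC[C@@H]1C(C)(C)CC[C@@H]2O[C@]12C | intermediate
7 | 2,2,2-trifluoroethyl acrylate | C=CC(=O)OCC(F)(F)F | starting material
8 | trifluoroethyl 3-(ring A)propanoate with free C1 hydroxyl (C9 trans to O1 and C6) | O=C(CC[C@]1(C)[C@@H](O)CCC(C)(C)[C@H]1CO[Si](C)(C)C(C)(C)C)OCC(F)(F)F | intermediate (not isolated)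
9 | trans-fused 1,7-lactone (5-(silyloxymethyl)-4a,6,6-trimethyl-octahydrochromen-2-one; C20, C6 and O1 cis) | CC(C)(C)[Si](C)(C)OC[C@@H]1C(C)(C)CC[C@@H]2OC(=O)CC[C@@]12C | intermediate
10 | 8-[(ethylsulfanyl)carbonyl] derivative of 9 (C8 epimers) | CC(C)(C)[Si](C)(C)OC[C@@H]1C(C)(C)CC[C@@H]2OC(=O)C(C(=O)SCC)C[C@@]12C | intermediate
11 | 8-(phenylselanyl) derivative of 10 | CC(C)(C)[Si](C)(C)OC[C@@H]1C(C)(C)CC[C@@H]2OC(=O)C(C(=O)SCC)([Se]c3ccccc3)C[C@@]12C | intermediate (not isolated)
12 | 8,9-didehydro derivative of 10 | CC(C)(C)[Si](C)(C)OC[C@@H]1C(C)(C)CC[C@@H]2OC(=O)C(C(=O)SCC)=C[C@@]12C | intermediate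
13 | buta-1,3-diene | C=CC=C | starting material
14 | Diels–Alder adduct (ring C cis-fused, anti to C20; thioester syn to C20) | CC(C)(C)[Si](C)(C)OC[C@@H]1C(C)(C)CC[C@@H]2OC(=O)[C@@]3(C(=O)SCC)CC=CC[C@H]3[C@@]12C | intermediate
15 | ethynyltrimethylsilane | C#C[Si](C)(C)C | starting material
16 | C15 (trimethylsilyl)ynone of 14 | CC(C)(C)[Si](C)(C)OC[C@@H]1C(C)(C)CC[C@@H]2OC(=O)[C@@]3(C(=O)C#C[Si](C)(C)C)CC=CC[C@H]3[C@@]12C | intermediate
17 | C15 propargylic alcohols (C15 epimers) | CC(C)(C)[Si](C)(C)OC[C@@H]1C(C)(C)CC[C@@H]2OC(=O)[C@@]3(C(O)C#C[Si](C)(C)C)CC=CC[C@H]3[C@@]12C | intermediate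
18 | lithium 7-carboxylate, free C1 and C15 hydroxyls, terminal alkyne | [Li+].[O-]C(=O)[C@@]1(C(O)C#C)CC=CC[C@H]1[C@]2(C)[C@@H](O)CCC(C)(C)[C@H]2CO[Si](C)(C)C(C)(C)C | intermediate (not isolated)
19 | allyl 7-ester of 18 | C=CCOC(=O)[C@@]1(C(O)C#C)CC=CC[C@H]1[C@]2(C)[C@@H](O)CCC(C)(C)[C@H]2CO[Si](C)(C)C(C)(C)C | intermediate
20 | cyclised C17 tributylstannyl alkene (C15 epimers, alkene geometry open) | CCCC[Sn](CCCC)(CCCC)C=C1[C@@H]2CC[C@@H]([C@]3(C)[C@@H](O)CCC(C)(C)[C@H]3CO[Si](C)(C)C(C)(C)C)[C@](C2)(C(=O)OCC=C)C1O | intermediate (not isolated)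
21 | allyl 1,15-dihydroxy-6-(silyloxy)-6,7-seco-ent-kaur-16-en-7-oate (C15 epimers; C5, C8, C9, C10, C13 as in 32) | C=C1[C@@H]2CC[C@@H]([C@]3(C)[C@@H](O)CCC(C)(C)[C@H]3CO[Si](C)(C)C(C)(C)C)[C@](C2)(C(=O)OCC=C)C1O | intermediate
22 | allyl 1,15-dioxo-6-(silyloxy)-6,7-seco-ent-kaur-16-en-7-oate | C=C1[C@@H]2CC[C@@H]([C@]3(C)C(=O)CCC(C)(C)[C@H]3CO[Si](C)(C)C(C)(C)C)[C@](C2)(C(=O)OCC=C)C1=O | intermediate
23 | (15R)-15-hydroxy-1-oxo analogue of 22 | C=C1[C@@H]2CC[C@@H]([C@]3(C)C(=O)CCC(C)(C)[C@H]3CO[Si](C)(C)C(C)(C)C)[C@](C2)(C(=O)OCC=C)[C@@H]1O | intermediate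
24 | 15-acetate of 23 | C=C1[C@@H]2CC[C@@H]([C@]3(C)C(=O)CCC(C)(C)[C@H]3CO[Si](C)(C)C(C)(C)C)[C@](C2)(C(=O)OCC=C)[C@@H]1OC(C)=O | intermediate
25 | 2,3-didehydro derivative of 24 (ring A enone) | C=C1[C@@H]2CC[C@@H]([C@]3(C)C(=O)C=CC(C)(C)[C@H]3CO[Si](C)(C)C(C)(C)C)[C@](C2)(C(=O)OCC=C)[C@@H]1OC(C)=O | intermediate
26 | C6 alcohol | C=C1[C@@H]2CC[C@@H]([C@]3(C)C(=O)C=CC(C)(C)[C@H]3CO)[C@](C2)(C(=O)OCC=C)[C@@H]1OC(C)=O | intermediate
27 | C6 aldehyde | C=C1[C@@H]2CC[C@@H]([C@]3(C)C(=O)C=CC(C)(C)[C@H]3C=O)[C@](C2)(C(=O)OCC=C)[C@@H]1OC(C)=O | intermediate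
28 | C6 dimethyl acetal, allyl ester | C=C1[C@@H]2CC[C@@H]([C@]3(C)C(=O)C=CC(C)(C)[C@H]3C(OC)OC)[C@](C2)(C(=O)OCC=C)[C@@H]1OC(C)=O | intermediate
29 | 15-acetoxy-6,6-dimethoxy-1-oxo-6,7-seco-ent-kaura-2,16-dien-7-oic acid | C=C1[C@@H]2CC[C@@H]([C@]3(C)C(=O)C=CC(C)(C)[C@H]3C(OC)OC)[C@](C2)(C(=O)O)[C@@H]1OC(C)=O | intermediate
30 | 20-hydroxy derivative of 29 | C=C1[C@@H]2CC[C@@H]([C@]3(CO)C(=O)C=CC(C)(C)[C@H]3C(OC)OC)[C@](C2)(C(=O)O)[C@@H]1OC(C)=O | intermediate (not isolated)
31 | 7,20-lactone with C6 dimethyl acetal | C=C1[C@@H]2CC[C@@H]3[C@](C2)(C(=O)OC[C@]32C(=O)C=CC(C)(C)[C@H]2C(OC)OC)[C@@H]1OC(C)=O | intermediate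
32 | CNP0108627.4 | C=C1[C@@H]2CC[C@@H]3[C@](C2)(C(=O)OC[C@]32C(=O)C=CC(C)(C)[C@H]2C=O)[C@@H]1OC(C)=O | target

**Step count and risks**

Total step count: 23. Longest linear sequence: 23 steps (1 to 32).

Steps most likely to fail:

Step 22. The enzyme may bind the acid unproductively, or oxidise other positions (the C18 and C19 methyl groups, allylic C–H bonds of rings C and D, the exocyclic alkene) instead of C20. The fallback uses known chemistry and runs from 29 back to 31. Luche reduction (NaBH4, CeCl3·7H2O, MeOH) of the ring A enone gives the C1 allylic alcohol F1; hydride should enter anti to the axial C20 methyl group, so O1 is cis to C20. Et2SiH2 and [Ir(cod)OMe]2 convert the hydroxyl and the acid into the bis(diethylsilyl) compound F2. With [Ir(cod)OMe]2, 3,4,7,8-tetramethyl-1,10-phenanthroline and norbornene at 80 °C, hydroxyl-directed dehydrogenative silylation should take place at C20, the only primary C–H position γ to O1, and aqueous work-up gives the oxasilolane acid F3. Tamao–Fleming oxidation (H2O2, KHCO3, KF) gives the 1,20-diol acid F4, which is lactonised (EDC·HCl, DMAP) to the 1-hydroxy 7,20-lactone F5. MnO2 oxidises the allylic alcohol and the route is rejoined at 31.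

Step 9. The cycloaddition may stall at C9, which sits next to the quaternary C10, while the electrophilic dienophile hydrates or polymerises, or the Lewis acid may cleave the silyl ether. The fallback runs from 12 to 14 through a polar cycloaddition and a deoxygenation. The far more nucleophilic 2-(trimethylsilyloxy)buta-1,3-diene is added without Lewis acid (toluene, rt) to give the silyl enol ether adduct F6, with the silyloxy carbon as C12 and the same facial course. CsF and PhNTf2 in DME convert the regiodefined enol ether into the C12 vinyl triflate F7. Reduction of the triflate with Pd(OAc)2, PPh3 and tributylammonium formate in DMF then gives 14.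

Step 6. The tertiary radical may be reduced or lose a β-hydrogen before it adds to the acrylate, or add without face control. The fallback is a polar sequence from 6 to 9. LiClO4 in Et2O promotes Meinwald rearrangement of the epoxide by hydride shift from C1 to C10 and gives the C1 ketone F8. KOtBu (cat.) and methyl acrylate in t-BuOH bring about Michael addition of the more substituted enolate at C10, anti to the C5 side chain, to give the keto ester F9. NaBH4 in MeOH delivers hydride axially, anti to the axial C20 methyl group, and gives the hydroxy ester F10 with O1 cis to C20. PPTS in toluene then closes the lactone with loss of methanol and returns the route at 9.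

Further compounds
F1 | step 22 | C1 allylic alcohol from 29 (O1 cis to C20) | C=C1[C@@H]2CC[C@@H]([C@]3(C)[C@@H](O)C=CC(C)(C)[C@H]3C(OC)OC)[C@](C2)(C(=O)O)[C@@H]1OC(C)=O
F2 | step 22 | O1 diethylsilyl ether and diethylsilyl ester of F1 | C=C1[C@@H]2CC[C@@H]([C@]3(C)[C@@H](O[SiH](CC)CC)C=CC(C)(C)[C@H]3C(OC)OC)[C@](C2)(C(=O)O[SiH](CC)CC)[C@@H]1OC(C)=O
F3 | step 22 | oxasilolane acid (O1–SiEt2–C20) | C=C1[C@@H]2CC[C@@H]([C@]34C[Si](CC)(CC)O[C@H]3C=CC(C)(C)[C@H]4C(OC)OC)[C@](C2)(C(=O)O)[C@@H]1OC(C)=O
F4 | step 22 | 1,20-diol acid | C=C1[C@@H]2CC[C@@H]([C@]3(CO)[C@@H](O)C=CC(C)(C)[C@H]3C(OC)OC)[C@](C2)(C(=O)O)[C@@H]1OC(C)=O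
F5 | step 22 | 1-hydroxy 7,20-lactone | C=C1[C@@H]2CC[C@@H]3[C@](C2)(C(=O)OC[C@]32[C@@H](O)C=CC(C)(C)[C@H]2C(OC)OC)[C@@H]1OC(C)=O
F6 | step 9 | C12 trimethylsilyl enol ether adduct | CC(C)(C)[Si](C)(C)OC[C@@H]1C(C)(C)CC[C@@H]2OC(=O)[C@@]3(C(=O)SCC)CC=C(O[Si](C)(C)C)C[C@H]3[C@@]12C
F7 | step 9 | C12 vinyl triflate | CC(C)(C)[Si](C)(C)OC[C@@H]1C(C)(C)CC[C@@H]2OC(=O)[C@@]3(C(=O)SCC)CC=C(OS(=O)(=O)C(F)(F)F)C[C@H]3[C@@]12C
F8 | step 6 | 3-(silyloxymethyl)-2,4,4-trimethylcyclohexanone (C10 epimers) | CC1C(=O)CCC(C)(C)[C@H]1CO[Si](C)(C)C(C)(C)C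
F9 | step 6 | methyl 3-(1-methyl-2-oxocyclohexyl)propanoate keto ester (C9 trans to C6) | COC(=O)CC[C@]1(C)C(=O)CCC(C)(C)[C@H]1CO[Si](C)(C)C(C)(C)C
F10 | step 6 | methyl hydroxy ester (O1 cis to C20) | COC(=O)CC[C@]1(C)[C@@H](O)CCC(C)(C)[C@H]1CO[Si](C)(C)C(C)(C)C
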